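**Retrosynthetic overview**

1. The target is traced back, through O-acetylation and a one-pot removal of an N-Boc group and a dioxolane, to an N-Boc cis-2,6-disubstituted piperidin-3-one; its C3 ketone is reduced under substrate control to the all-cis alcohol.
2. Key disconnection: the C5–C6 bond of the piperidine. The piperidinone arises from a spiro-oxazolidine by a zinc-mediated intramolecular homo-Mannich ring expansion, in which a cyclopropanol (latent C5 homoenolate of the C3 ketone) attacks the imine carbon C6.
3. Enabling feature: the C3 oxygen and N1 are linked twice, directly through C2 (N1–C2–C3–O, a 1,2-amino alcohol) and through C4–C5–C6 (a γ-amino ketone at the C3 ketone level). C3/C4/C5 can therefore be stored as a cyclopropanol ring and N1/C2/C3/O/C6 as an oxazolidine ring; cleaving the C3–C5 and O–C6 bonds of this spiro bicycle while C5 bonds to C6 delivers the six-membered ring.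
4. The oxazolidine comes from a D-alanine-derived aminocyclopropanol (Kulinkovich reaction) and a ketal-protected 14-oxopentadecanal (acetoacetic ester synthesis on 12-bromododecan-1-ol). C2 is the only purchased stereocentre and is relayed to C6 in the key step and to C3 in the reduction.
5. Ring order: cyclopropane (temporary, step 2), oxazolidine (temporary, step 7), piperidine (step 8, with loss of both temporary rings).

Key step: step 8

Remark: the SMILES is read as the all-cis (2R,3R,6S) piperidine; the locants N1 and C2 to C6 used below are those of the piperidine ring of the target.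

**Route**

Step 1
Reactants: 1 D-alanine methyl ester hydrochloride
Product: 2 methyl (2R)-2-(dibenzylamino)propanoate
Conditions: BnBr, K2CO3, MeCN, 60 °C
Reagents that add atoms: benzyl bromide, BrCc1ccccc1
Why: Exhaustive N-benzylation (SN2 alkylation) under carbonate buffering is a standard, non-racemising entry to N,N-dibenzyl amino esters; the C2 stereocentre is purchased with D-alanine and is not touched.

Step 2
Reactants: 2 methyl (2R)-2-(dibenzylamino)propanoate
Product: 3 1-[(1R)-1-(dibenzylamino)ethyl]cyclopropan-1-ol
Conditions: EtMgBr (3 equiv, slow addition), Ti(OiPr)4 (0.3 equiv), THF, 0 °C to rt; aq. NH4Cl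
Reagents that add atoms: ethylmagnesium bromide, CC[Mg]Br
Why: Kulinkovich cyclopropanation, in which the titanacyclopropane formed from EtMgBr and Ti(OiPr)4 adds twice to the ester carbonyl, is well established for N,N-dibenzyl α-amino esters and its weakly basic titanium intermediates should leave the α-stereocentre intact; the step builds on purpose the cyclopropane C–C bond that is absent from the target.

Step 3
Reactants: 3 1-[(1R)-1-(dibenzylamino)ethyl]cyclopropan-1-ol
Product: 4 1-[(1R)-1-aminoethyl]cyclopropan-1-ol
Conditions: H2 (1 atm), Pd(OH)2/C, MeOH, rt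
Reagents that add atoms: none
Why: Hydrogenolytic N-debenzylation frees the primary amine, while the unactivated cyclopropanol should be inert to hydrogen at ambient pressure; the amine is used crude.

Step 4
Reactants: 5 ethyl acetoacetate; 6 12-bromododecan-1-ol
Product: 8 15-hydroxypentadecan-2-one, via ethyl 2-acetyl-14-hydroxytetradecanoate 7 (not isolated)
Conditions: NaOEt, NaI (cat.), EtOH, reflux; then aq. NaOH, rt; then aq. HCl, 60 °C
Reagents that add atoms: none
Why: Acetoacetic ester synthesis: C-alkylation of the stabilised enolate by the primary bromide (the enolate is far less basic than an alkoxide, so the free alcohol is tolerated), then saponification and decarboxylation of the β-keto acid to the methyl ketone.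

Step 5
Reactants: 8 15-hydroxypentadecan-2-one
Product: 9 13-(2-methyl-1,3-dioxolan-2-yl)tridecan-1-ol
Conditions: HOCH2CH2OH, TsOH (cat.), toluene, reflux, Dean–Stark
Reagents that add atoms: ethane-1,2-diol, OCCO
Why: Acid-catalysed ketalisation with azeotropic removal of water masks the methyl ketone as a dioxolane that should survive the organozinc and hydride steps.

Step 6
Reactants: 9 13-(2-methyl-1,3-dioxolan-2-yl)tridecan-1-ol
Product: 10 13-(2-methyl-1,3-dioxolan-2-yl)tridecanal
Conditions: TEMPO (cat.), PhI(OAc)2, CH2Cl2, rt
Reagents that add atoms: none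
Why: Oxoammonium-mediated (TEMPO) oxidation of the primary alcohol should stop cleanly at the aldehyde and tolerate the ketal.

Step 7
Reactants: 4 1-[(1R)-1-aminoethyl]cyclopropan-1-ol; 10 13-(2-methyl-1,3-dioxolan-2-yl)tridecanal
Product: 11 (7R)-7-methyl-5-[12-(2-methyl-1,3-dioxolan-2-yl)dodecyl]-4-oxa-6-azaspiro[2.4]heptane (both C5 epimers, in ring–chain equilibrium with the open hydroxy imine)
Conditions: 4 Å molecular sieves, CH2Cl2, rt
Reagents that add atoms: none
Why: Condensation of the primary amine with the aldehyde gives the imine, which the neighbouring tertiary hydroxyl captures as a 1,3-oxazolidine (N,O-acetal formation); the acetal carbon forms as both epimers, which is of no consequence because it becomes trigonal again in step 8.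

Step 8
Reactants: 11 (7R)-7-methyl-5-[12-(2-methyl-1,3-dioxolan-2-yl)dodecyl]-4-oxa-6-azaspiro[2.4]heptane
Product: 15 tert-butyl (2R,6S)-2-methyl-6-[12-(2-methyl-1,3-dioxolan-2-yl)dodecyl]-3-oxopiperidine-1-carboxylate, via ethylzinc cyclopropoxide imine 12 (not isolated), via zinc homoenolate 13 (not isolated), via piperidinone zinc amide 14 (not isolated)
Conditions: Et2Zn (1.5 equiv), Zn(OTf)2 (10 mol%), THF, 0 to 50 °C; then Boc2O, 50 °C; then H2O
Reagents that add atoms: di-tert-butyl dicarbonate, CC(C)(C)OC(=O)OC(=O)OC(C)(C)C
Why: Proposed new method: Et2Zn traps the open hydroxy-imine tautomer of 11 on oxygen (Zn(OTf)2 speeds the ring–chain exchange and activates the imine), so both acetal epimers of 11 should drain into the same N,O-chelated ethylzinc cyclopropoxide (E)-imine 12; strain-driven β-carbon elimination (the two cyclopropane CH2 groups are equivalent, so no regiochemical question arises) gives the β-zincio ketone 13, whose C–Zn carbon adds to the imine carbon to form the C5–C6 bond, and the zinc amide 14 is acylated in the same flask by Boc2O. The closest known reactions are the ring opening of cyclopropanols to zinc homoenolates by Et2Zn, their intermolecular homo-Mannich additions to activated imines, and acid-promoted cyclopropanol–iminium cyclisations; the new element is the intramolecular case in which the imine nitrogen sits on the carbon next to the carbinol centre, so that the cyclopropanol is expanded into a piperidin-3-one. The piperidine ring closes in the 6-endo-trig mode (the C=N bond lies inside the new ring), while the cyclopropane and the oxazolidine, neither of which is in the target, are both cleaved. The new C6 stereocentre is controlled by the D-alanine-derived C2 centre: in a chair-like transition state the C2 methyl group is equatorial and the side chain of the (E)-imine is held equatorial, which should give the 2,6-cis (2R,6S) isomer, also the thermodynamically preferred one. The step needs C–C bond formation to outrun protonation or ethyl transfer and must not epimerise C2; the intramolecular six-membered closure, the low basicity of organozinc species and the fact that the C3 ketone appears only at the moment of ring opening should secure this.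

Step 9
Reactants: 15 tert-butyl (2R,6S)-2-methyl-6-[12-(2-methyl-1,3-dioxolan-2-yl)dodecyl]-3-oxopiperidine-1-carboxylate
Product: 16 tert-butyl (2R,3R,6S)-3-hydroxy-2-methyl-6-[12-(2-methyl-1,3-dioxolan-2-yl)dodecyl]piperidine-1-carboxylate
Conditions: LiBH(s-Bu)3, THF, −78 °C; then H2O
Reagents that add atoms: none
Why: Substrate-controlled hydride reduction: allylic 1,3-strain with the carbamate places the C2 methyl group (and the C6 chain) pseudo-axial on one face, so the bulky borohydride should attack the C3 carbonyl from the opposite face and leave the hydroxyl cis to both substituents (3R), as known for N-acyl 2-substituted piperidin-3-ones.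

Step 10
Reactants: 16 tert-butyl (2R,3R,6S)-3-hydroxy-2-methyl-6-[12-(2-methyl-1,3-dioxolan-2-yl)dodecyl]piperidine-1-carboxylate
Product: 17 tert-butyl (2R,3R,6S)-3-acetoxy-2-methyl-6-[12-(2-methyl-1,3-dioxolan-2-yl)dodecyl]piperidine-1-carboxylate
Conditions: Ac2O, DMAP (cat.), pyridine, CH2Cl2, rt
Reagents that add atoms: acetic anhydride, CC(=O)OC(C)=O
Why: DMAP-catalysed O-acylation of the secondary alcohol proceeds with retention at C3, the nitrogen being blocked as its carbamate.

Step 11
Reactants: 17 tert-butyl (2R,3R,6S)-3-acetoxy-2-methyl-6-[12-(2-methyl-1,3-dioxolan-2-yl)dodecyl]piperidine-1-carboxylate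
Product: 18 (2R,3R,6S)-2-methyl-6-(13-oxotetradecyl)piperidin-3-yl acetate, (−)-3-O-acetylspectaline
Conditions: TFA, H2O, CH2Cl2, 0 °C to rt; then cold aq. NaHCO3
Reagents that add atoms: water, O
Why: Acidolysis removes the Boc group (tert-butyl cation loss, then decarboxylation) and the water present hydrolyses the dioxolane in the same operation, while the secondary acetate should be stable to aqueous acid at ambient temperature; a cold bicarbonate work-up limits O-to-N acetyl migration.

**Compound list**

1 | D-alanine methyl ester hydrochloride | Cl.COC(=O)[C@@H](C)N | starting material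
2 | methyl (2R)-2-(dibenzylamino)propanoate | COC(=O)[C@@H](C)N(Cc1ccccc1)Cc1ccccc1 | intermediate
3 | 1-[(1R)-1-(dibenzylamino)ethyl]cyclopropan-1-ol | C[C@@H](N(Cc1ccccc1)Cc1ccccc1)C1(O)CC1 | intermediate
4 | 1-[(1R)-1-aminoethyl]cyclopropan-1-ol | C[C@@H](N)C1(O)CC1 | intermediate
5 | ethyl acetoacetate | CCOC(=O)CC(C)=O | starting material
6 | 12-bromododecan-1-ol | OCCCCCCCCCCCCBr | starting material
7 | ethyl 2-acetyl-14-hydroxytetradecanoate (not isolated) | CCOC(=O)C(CCCCCCCCCCCCO)C(C)=O | intermediate
8 | 15-hydroxypentadecan-2-one | CC(=O)CCCCCCCCCCCCCO | intermediate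
9 | 13-(2-methyl-1,3-dioxolan-2-yl)tridecan-1-ol | CC1(OCCO1)CCCCCCCCCCCCCO | intermediate
10 | 13-(2-methyl-1,3-dioxolan-2-yl)tridecanal | CC1(OCCO1)CCCCCCCCCCCCC=O | intermediate
11 | (7R)-7-methyl-5-[12-(2-methyl-1,3-dioxolan-2-yl)dodecyl]-4-oxa-6-azaspiro[2.4]heptane, both C5 epimers | C[C@H]1NC(CCCCCCCCCCCCC2(C)OCCO2)OC13CC3 | intermediate
12 | ethylzinc 1-[(1R)-1-{(E)-[13-(2-methyl-1,3-dioxolan-2-yl)tridecylidene]amino}ethyl]cyclopropan-1-olate (not isolated) | CC[Zn]OC1(CC1)[C@@H](C)/N=C/CCCCCCCCCCCCC1(C)OCCO1 | intermediate
13 | ethyl{(4R)-4-{(E)-[13-(2-methyl-1,3-dioxolan-2-yl)tridecylidene]amino}-3-oxopentyl}zinc, the zinc homoenolate (not isolated) | CC[Zn]CCC(=O)[C@@H](C)/N=C/CCCCCCCCCCCCC1(C)OCCO1 | intermediate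
14 | N-ethylzinc amide of (2R,6S)-2-methyl-6-[12-(2-methyl-1,3-dioxolan-2-yl)dodecyl]piperidin-3-one (not isolated) | CC[Zn]N1[C@H](C)C(=O)CC[C@@H]1CCCCCCCCCCCCC2(C)OCCO2 | intermediate
15 | tert-butyl (2R,6S)-2-methyl-6-[12-(2-methyl-1,3-dioxolan-2-yl)dodecyl]-3-oxopiperidine-1-carboxylate | CC1(OCCO1)CCCCCCCCCCCC[C@H]2CCC(=O)[C@@H](C)N2C(=O)OC(C)(C)C | intermediate
16 | tert-butyl (2R,3R,6S)-3-hydroxy-2-methyl-6-[12-(2-methyl-1,3-dioxolan-2-yl)dodecyl]piperidine-1-carboxylate | CC1(OCCO1)CCCCCCCCCCCC[C@H]2CC[C@@H](O)[C@@H](C)N2C(=O)OC(C)(C)C | intermediate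
17 | tert-butyl (2R,3R,6S)-3-acetoxy-2-methyl-6-[12-(2-methyl-1,3-dioxolan-2-yl)dodecyl]piperidine-1-carboxylate | CC1(OCCO1)CCCCCCCCCCCC[C@H]2CC[C@@H](OC(C)=O)[C@@H](C)N2C(=O)OC(C)(C)C | intermediate
18 | (2R,3R,6S)-2-methyl-6-(13-oxotetradecyl)piperidin-3-yl acetate, (−)-3-O-acetylspectaline | CC(=O)CCCCCCCCCCCC[C@H]1CC[C@@H](OC(C)=O)[C@@H](C)N1 | target

**Summary**

Total step count: 11.
Longest linear sequence: 8 steps (steps 1, 2, 3, 7, 8, 9, 10, 11; the aldehyde branch through steps 4 to 6 is equally long).

Steps most likely to fail:

1. Step 8 (Proposed new method). The zinc homoenolate may be protonated or transfer its ethyl group faster than it closes the ring, or the open imine may tautomerise through an aza-allyl shift and erode the C2 configuration. Any 2,6-trans isomer would also have to be removed before base contact, because epimerisation at C2 would turn it into the enantiomer of 15. Fallback by known chemistry, setting out from 3 together with 10 and returning to the route at 15: Pd(OAc)2-catalysed aerobic ring opening of 3 (pyridine, O2, toluene, 80 °C) should give (4R)-4-(dibenzylamino)pent-1-en-3-one F1. A thiazolium-catalysed Stetter reaction of 10 with F1 (3-benzyl-5-(2-hydroxyethyl)-4-methylthiazolium chloride, Et3N, EtOH, 70 °C) forms the C5–C6 bond intermolecularly and should give (2R)-2-(dibenzylamino)-18-(2-methyl-1,3-dioxolan-2-yl)octadecane-3,6-dione F2. Hydrogenolysis (H2, Pd(OH)2/C, MeOH) frees (2R)-2-amino-18-(2-methyl-1,3-dioxolan-2-yl)octadecane-3,6-dione F3, which condenses onto the C6 ketone to the cyclic imine (2R)-2-methyl-6-[12-(2-methyl-1,3-dioxolan-2-yl)dodecyl]-4,5-dihydro-2H-pyridin-3-one F4. In the same flask F4 is hydrogenated from the face opposite the C2 methyl group to (2R,6S)-2-methyl-6-[12-(2-methyl-1,3-dioxolan-2-yl)dodecyl]piperidin-3-one F5, and Boc2O then gives 15. This fallback closes the ring at N1–C6 rather than at C5–C6.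

2. Step 9. Facial selectivity of hydride delivery may be poor, or the basic borohydride may enolise the α-amino ketone, so that the C3 epimer forms alongside 16. Fallback, setting out from 15 and returning at 17: the two alcohols are separated, 16 goes on through step 10, and the epimer tert-butyl (2R,3S,6S)-3-hydroxy-2-methyl-6-[12-(2-methyl-1,3-dioxolan-2-yl)dodecyl]piperidine-1-carboxylate F6 is esterified with inversion at C3 under Mitsunobu conditions (PPh3, DIAD, AcOH, THF, 0 °C to rt). This gives 17 directly, so both reduction products converge.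

3. Step 11. The acetate may be lost during the aqueous acid treatment, or the acetyl group may shift from oxygen to nitrogen once the ammonium salt is neutralised. Fallback, setting out from 16 and returning at 18: the order is inverted. Aqueous HCl in THF removes the Boc group and the dioxolane from 16 to give (−)-spectaline hydrochloride F7. The hydroxyl of F7 is then acetylated selectively with acetyl chloride in TFA, where the protonated nitrogen cannot react (O-selective acylation of an amino alcohol salt), and careful cold neutralisation gives 18.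

**Further compounds**

F1 | step 8 | (4R)-4-(dibenzylamino)pent-1-en-3-one | C=CC(=O)[C@@H](C)N(Cc1ccccc1)Cc1ccccc1
F2 | step 8 | (2R)-2-(dibenzylamino)-18-(2-methyl-1,3-dioxolan-2-yl)octadecane-3,6-dione | C[C@@H](N(Cc1ccccc1)Cc1ccccc1)C(=O)CCC(=O)CCCCCCCCCCCCC1(C)OCCO1
F3 | step 8 | (2R)-2-amino-18-(2-methyl-1,3-dioxolan-2-yl)octadecane-3,6-dione | C[C@@H](N)C(=O)CCC(=O)CCCCCCCCCCCCC1(C)OCCO1
F4 | step 8 | (2R)-2-methyl-6-[12-(2-methyl-1,3-dioxolan-2-yl)dodecyl]-4,5-dihydro-2H-pyridin-3-one | CC1(OCCO1)CCCCCCCCCCCCC2=N[C@H](C)C(=O)CC2
F5 | step 8 | (2R,6S)-2-methyl-6-[12-(2-methyl-1,3-dioxolan-2-yl)dodecyl]piperidin-3-one | CC1(OCCO1)CCCCCCCCCCCC[C@H]2CCC(=O)[C@@H](C)N2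
F6 | step 9 | tert-butyl (2R,3S,6S)-3-hydroxy-2-methyl-6-[12-(2-methyl-1,3-dioxolan-2-yl)dodecyl]piperidine-1-carboxylate | CC1(OCCO1)CCCCCCCCCCCC[C@H]2CC[C@H](O)[C@@H](C)N2C(=O)OC(C)(C)C
F7 | step 11 | (−)-spectaline hydrochloride, 14-[(2S,5R,6R)-5-hydroxy-6-methylpiperidin-2-yl]tetradecan-2-one hydrochloride | Cl.CC(=O)CCCCCCCCCCCC[C@H]1CC[C@@H](O)[C@@H](C)N1
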